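The bond between C4 and C4a of the dihydropyranone ring B (O1, C2, C3, C4, C4a, C8a) is the one disconnected. The double bond C4a=C8a, which ring B shares with the lactone ring A (C4a, C5, C6, O7, C8, C8a), carries O1 on C8a. It is therefore an enol ether, and C4a is its electron-rich terminus. In the key step this carbon attacks an activated carboxyl group held on the O1 tether. This acylation of Friedel-Crafts type closes ring B and delivers the C4 ketone and the fully substituted ring-fusion alkene at once. The precursor is ring A with a 3-oxy-decanoic acid side chain: O1 on C8a, (S)-C2 bearing heptyl, then CH2CO2H.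

Key step: step 9

Assumption: (S)-1,2-epoxydodecane is taken as a purchasable building block of high enantiomeric purity; the atom labels O1 to C8a refer to the pyrano[2,3-c]pyran numbering of the target.

Step 1
Reactants: 1 (S)-1,2-epoxydodecane; 2 methyl propiolate
Product: 4 methyl (S)-5-hydroxypentadec-2-ynoate, via methyl lithiopropiolate 3 (not isolated)
Conditions: 2, n-BuLi, THF, −78 °C; BF3·OEt2, then 1, −78 °C; aq. NH4Cl
Reagents that add atoms: none
Why: Yamaguchi-Hirao alkynylation, in which the lithium acetylide of 2 is stable at −78 °C and BF3 activation lets it open the epoxide by SN2 attack at the unsubstituted CH2, so the C–O bond of the stereocentre is never broken and the (S) configuration of 1 is carried over unchanged.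

Step 2
Reactants: 4 methyl (S)-5-hydroxypentadec-2-ynoate
Product: 6 (S)-6-decyltetrahydro-2H-pyran-2-one, via methyl (S)-5-hydroxypentadecanoate 5 (not isolated)
Conditions: H2 (1 atm), 10% Pd/C, EtOAc, rt; filter; TsOH·H2O (cat.), PhMe, 80 °C
Reagents that add atoms: none
Why: Heterogeneous hydrogenation takes the ynoate to the saturated ester, and acid-catalysed lactonization (intramolecular transesterification, six-membered exo-trig closure by the C5 hydroxyl) then forms ring A with loss of methanol, the carbinol C–O bond and hence the (S) centre staying intact.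

Step 3
Reactants: 6 (S)-6-decyltetrahydro-2H-pyran-2-one
Product: 8 (6S)-6-decyl-3-hydroxytetrahydro-2H-pyran-2-one (both C3 epimers), via potassium lactone enolate 7 (not isolated)
Conditions: KN(SiMe3)2, THF, −78 °C; (±)-trans-2-(phenylsulfonyl)-3-phenyloxaziridine, −78 °C; AcOH
Reagents that add atoms: 2-(phenylsulfonyl)-3-phenyloxaziridine (Davis oxaziridine), O=S(=O)(c1ccccc1)N1OC1c1ccccc1
Why: Davis enolate hydroxylation, in which the potassium enolate of the lactone attacks the electrophilic oxygen of the N-sulfonyloxaziridine; the mixture of epimers at the new carbinol carbon is of no concern because that carbon becomes sp2 in step 4, and the non-enolisable decyl-bearing centre is untouched.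

Step 4
Reactants: 8 (6S)-6-decyl-3-hydroxytetrahydro-2H-pyran-2-one (both C3 epimers)
Product: 10 (S)-6-decyl-3-hydroxy-5,6-dihydro-2H-pyran-2-one, via keto lactone 9 (not isolated)
Conditions: Dess-Martin periodinane (1.2 equiv), CH2Cl2, 0 °C to rt
Reagents that add atoms: none
Why: Dess-Martin oxidation of the secondary alpha-hydroxy lactone gives the alpha-keto lactone, which should tautomerise spontaneously to the conjugated, hydrogen-bonded enol (a diosphenol-type 3-hydroxy-5,6-dihydropyranone) that serves as the acidic partner of step 7.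

Step 5
Reactants: 11 tert-butyl acetoacetate; 12 1-bromohexane
Product: 14 tert-butyl 3-oxodecanoate, via acetoacetate dianion 13 (not isolated)
Conditions: NaH, THF, 0 °C; n-BuLi, 0 °C; 12, 0 °C to rt; 1 M HCl
Reagents that add atoms: none
Why: Weiler dianion alkylation, in which the terminal, less stabilised carbanion of the acetoacetate dianion is by far the more nucleophilic site, so the primary bromide is taken up by SN2 at the gamma carbon only.

Step 6
Reactants: 14 tert-butyl 3-oxodecanoate
Product: 15 tert-butyl (R)-3-hydroxydecanoate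
Conditions: RuCl2[(R)-BINAP] (0.2 mol %), H2 (50 atm), MeOH, 40 °C
Reagents that add atoms: none
Why: Noyori asymmetric hydrogenation of a beta-keto ester, in which chelation of ketone and ester to divalent ruthenium inside the chiral pocket of (R)-BINAP directs hydride to one face of the ketone and should give the (R)-3-hydroxy ester, the same sense as in the methyl acetoacetate case.

Step 7
Reactants: 10 (S)-6-decyl-3-hydroxy-5,6-dihydro-2H-pyran-2-one; 15 tert-butyl (R)-3-hydroxydecanoate
Product: 16 tert-butyl (S)-3-{[(S)-6-decyl-2-oxo-5,6-dihydro-2H-pyran-3-yl]oxy}decanoate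
Conditions: PPh3, DIAD (added last, dropwise), PhMe, 0 °C to rt
Reagents that add atoms: none
Why: Mitsunobu etherification, in which the enol (acidified by the adjacent lactone carbonyl) protonates the phosphine-azodicarboxylate adduct and its oxygen then displaces the oxyphosphonium group of 15 by SN2, so the O1–C2 bond forms with inversion from (R) to the (S) configuration required at C2, while the non-polar solvent and low temperature are chosen to hold back dehydration of the beta-hydroxy ester.

Step 8
Reactants: 16 tert-butyl (S)-3-{[(S)-6-decyl-2-oxo-5,6-dihydro-2H-pyran-3-yl]oxy}decanoate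
Product: 17 (S)-3-{[(S)-6-decyl-2-oxo-5,6-dihydro-2H-pyran-3-yl]oxy}decanoic acid
Conditions: TFA/CH2Cl2 (1:4), 0 °C to rt; evaporate, azeotrope with PhMe
Reagents that add atoms: none
Why: Acidolysis of the tert-butyl ester (alkyl-oxygen cleavage through the tert-butyl cation, lost as isobutene) frees the acid without any base, so the beta-alkoxy ester cannot eliminate, and the lactone and the electron-poor enol ether are expected to tolerate anhydrous TFA.

Step 9
Reactants: 17 (S)-3-{[(S)-6-decyl-2-oxo-5,6-dihydro-2H-pyran-3-yl]oxy}decanoic acid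
Product: 19 (2S,6S)-6-decyl-2-heptyl-2,3,5,6-tetrahydropyrano[2,3-c]pyran-4,8-dione (CNP0087259.2), via mixed trifluoroacetic anhydride 18 (not isolated)
Conditions: TFAA (1.5 equiv), CH2Cl2 (0.02 M), 0 °C, 30 min; then TfOH (10 mol %), 0 °C to rt
Reagents that add atoms: none
Why: Proposed new method: TFAA converts the acid into its mixed trifluoroacetic anhydride 18, catalytic TfOH makes the C4 acyl carbon acylium-like, C4a (the enol ether carbon that receives electron density from the O1 lone pair) attacks it, and the cation left at C8a, stabilised by O1, is quenched by loss of the proton on C4a, which restores the C4a=C8a double bond, now conjugated with the new ketone and the lactone. The closest known reaction types are the acid-mediated cyclisation of 3-aryloxyalkanoic acids to chroman-4-ones (intramolecular Friedel-Crafts acylation) and the C-acylation of simple alkyl enol ethers by TFAA or acid chlorides to beta-alkoxy enones; what is new is an enol ether that is also conjugated to a lactone carbonyl, whose lower nucleophilicity is the reason for the strong acid co-promoter. Ring B (O1, C2, C3, C4, C4a, C8a) closes in a six-membered mode that is exo with respect to the acyl C=O and endo with respect to the C4a=C8a alkene, which is geometrically easy because ring A holds O1 and the C4a hydrogen cis. No stereocentre is formed, and C2 and C6 take no part in any bond change. The selectivity needed is C-acylation at C4a alone with C2 left intact: with the three-atom tether, attack by C8a would have to build a strained five-membered ring at a carbon that already bears three non-hydrogen groups and would leave an unstabilised cation at C4a, there is no free hydroxyl that could be acylated instead, and the base-free medium gives the beta-alkoxy carbonyl unit no path to eliminate and re-add the enol, the process that could racemise C2.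

Compound list
1 | (S)-1,2-epoxydodecane | CCCCCCCCCC[C@H]1CO1 | starting material
2 | methyl propiolate | C#CC(=O)OC | starting material
3 | methyl 3-lithioprop-2-ynoate (lithium acetylide of 2, formed in the flask) | [Li+].[C-]#CC(=O)OC | intermediate
4 | methyl (S)-5-hydroxypentadec-2-ynoate | CCCCCCCCCC[C@H](O)CC#CC(=O)OC | intermediate
5 | methyl (S)-5-hydroxypentadecanoate (formed in the flask) | CCCCCCCCCC[C@H](O)CCCC(=O)OC | intermediate
6 | (S)-6-decyltetrahydro-2H-pyran-2-one | CCCCCCCCCC[C@H]1CCCC(=O)O1 | intermediate
7 | potassium (S)-6-decyl-5,6-dihydro-4H-pyran-2-olate (potassium enolate of 6, formed in the flask) | [K+].CCCCCCCCCC[C@H]1CCC=C([O-])O1 | intermediate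
8 | (6S)-6-decyl-3-hydroxytetrahydro-2H-pyran-2-one, mixture of C3 epimers | CCCCCCCCCC[C@H]1CCC(O)C(=O)O1 | intermediate
9 | (S)-6-decyldihydro-2H-pyran-2,3(4H)-dione (keto tautomer, formed in the flask) | CCCCCCCCCC[C@H]1CCC(=O)C(=O)O1 | intermediate
10 | (S)-6-decyl-3-hydroxy-5,6-dihydro-2H-pyran-2-one (enol of the alpha-keto lactone) | CCCCCCCCCC[C@H]1CC=C(O)C(=O)O1 | intermediate
11 | tert-butyl acetoacetate | CC(=O)CC(=O)OC(C)(C)C | starting material
12 | 1-bromohexane | CCCCCCBr | starting material
13 | sodium lithium dienediolate (dianion) of tert-butyl acetoacetate (formed in the flask) | [Na+].[Li+].C=C([O-])C=C([O-])OC(C)(C)C | intermediate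
14 | tert-butyl 3-oxodecanoate | CCCCCCCC(=O)CC(=O)OC(C)(C)C | intermediate
15 | tert-butyl (R)-3-hydroxydecanoate | CCCCCCC[C@@H](O)CC(=O)OC(C)(C)C | intermediate
16 | tert-butyl (S)-3-{[(S)-6-decyl-2-oxo-5,6-dihydro-2H-pyran-3-yl]oxy}decanoate | CCCCCCCCCC[C@H]1CC=C(O[C@@H](CCCCCCC)CC(=O)OC(C)(C)C)C(=O)O1 | intermediate
17 | (S)-3-{[(S)-6-decyl-2-oxo-5,6-dihydro-2H-pyran-3-yl]oxy}decanoic acid | CCCCCCCCCC[C@H]1CC=C(O[C@@H](CCCCCCC)CC(=O)O)C(=O)O1 | intermediate
18 | mixed anhydride of 17 with trifluoroacetic acid (formed in the flask) | CCCCCCCCCC[C@H]1CC=C(O[C@@H](CCCCCCC)CC(=O)OC(=O)C(F)(F)F)C(=O)O1 | intermediate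
19 | (2S,6S)-6-decyl-2-heptyl-2,3,5,6-tetrahydropyrano[2,3-c]pyran-4,8-dione (CNP0087259.2) | CCCCCCCCCC[C@H]1CC2=C(O[C@@H](CCCCCCC)CC2=O)C(=O)O1 | target

Total step count: 9.
Longest linear sequence: 7 steps (steps 1, 2, 3, 4, 7, 8 and 9, from epoxide 1 to target 19); the hydroxy ester branch (steps 5 and 6) joins at step 7.

Steps most likely to fail

Step 9 (proposed new method). The enol ether, deactivated by the lactone carbonyl, may attack the acyl electrophile too slowly. Protonation of the enol ether with cleavage of the O1 ether linkage, or intermolecular acylation, would then take over. The fallback uses known reactions only, leaves the route at 16 and rejoins it at 19. It makes C4a a vinyl-metal nucleophile that adds to a tethered aldehyde (intramolecular Nozaki-Hiyama-Kishi reaction).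
- Ester 16 is treated with Br2 in CH2Cl2 at −78 °C to give the dibromide tert-butyl (3S)-3-{[(6S)-3,4-dibromo-6-decyl-2-oxotetrahydro-2H-pyran-3-yl]oxy}decanoate F1, which is not isolated.
- Et3N removes HBr from it to leave the vinyl bromide tert-butyl (S)-3-{[(S)-4-bromo-6-decyl-2-oxo-5,6-dihydro-2H-pyran-3-yl]oxy}decanoate F2. The bromination is done at the ester stage so that no free acid can trap the bromo-oxocarbenium ion.
- TFA in CH2Cl2 gives (S)-3-{[(S)-4-bromo-6-decyl-2-oxo-5,6-dihydro-2H-pyran-3-yl]oxy}decanoic acid F3.
- BH3·SMe2 in THF at 0 °C reduces the acid, but not the lactone, to (S)-4-bromo-6-decyl-3-{[(S)-1-hydroxydecan-3-yl]oxy}-5,6-dihydro-2H-pyran-2-one F4.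
- Dess-Martin periodinane gives (S)-3-{[(S)-4-bromo-6-decyl-2-oxo-5,6-dihydro-2H-pyran-3-yl]oxy}decanal F5.
- CrCl2 with catalytic NiCl2 in DMF joins the vinyl carbon to the aldehyde and closes ring B as (2S,6S)-6-decyl-2-heptyl-4-hydroxy-3,4,5,6-tetrahydro-2H-pyrano[2,3-c]pyran-8-one F6 (both C4 epimers).
- Oxidation of this allylic alcohol with MnO2 or Dess-Martin periodinane should give 19.

Step 7. Elimination of the phosphonium-activated beta-hydroxy ester to the conjugated enoate may outrun substitution by the hindered, weakly nucleophilic enolate, and alkylation on carbon instead of oxygen is also possible. The fallback removes the acidifying ester from the alcohol partner and carries the carboxyl group as a protected primary alcohol. It leaves the route at 15 (with 10) and rejoins it at 17, so that 16 and step 8 are bypassed.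
- LiAlH4 in THF reduces 15 to (R)-decane-1,3-diol F7.
- TBSCl and imidazole in CH2Cl2 at 0 °C silylate the primary hydroxyl selectively to give (R)-1-[(tert-butyldimethylsilyl)oxy]decan-3-ol F8.
- Mitsunobu coupling of F8 with enol 10 (PPh3, DIAD, PhMe) proceeds with inversion and should give (S)-6-decyl-3-{[(S)-1-[(tert-butyldimethylsilyl)oxy]decan-3-yl]oxy}-5,6-dihydro-2H-pyran-2-one F9.
- HF·pyridine in THF frees (S)-6-decyl-3-{[(S)-1-hydroxydecan-3-yl]oxy}-5,6-dihydro-2H-pyran-2-one F10.
- Catalytic TEMPO with PhI(OAc)2 in MeCN/H2O oxidises F10 through the aldehyde (S)-3-{[(S)-6-decyl-2-oxo-5,6-dihydro-2H-pyran-3-yl]oxy}decanal F11 (not isolated) to acid 17.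

Step 4. The electron-rich enol may be over-oxidised or oxidatively degraded by the hypervalent iodine reagent as it forms, and this adds to any loss in the enolate hydroxylation before it. The fallback avoids the hydroxylation and oxidation pair altogether. It leaves the route at 6 and rejoins it at 10.
- Lactone 6 is heated with tert-butoxybis(dimethylamino)methane (Bredereck's reagent) in PhMe at 90 °C to give the enamino lactone (S,E)-6-decyl-3-[(dimethylamino)methylidene]tetrahydro-2H-pyran-2-one F12.
- Sensitised photooxygenation (O2, light, tetraphenylporphyrin, CH2Cl2, −78 °C) cleaves the enamine double bond with singlet oxygen to give keto lactone 9, which tautomerises to 10.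

Further compounds
F1 | step 9 | tert-butyl (3S)-3-{[(6S)-3,4-dibromo-6-decyl-2-oxotetrahydro-2H-pyran-3-yl]oxy}decanoate (diastereomers at the two brominated carbons) | CCCCCCCCCC[C@H]1CC(Br)C(Br)(O[C@@H](CCCCCCC)CC(=O)OC(C)(C)C)C(=O)O1
F2 | step 9 | tert-butyl (S)-3-{[(S)-4-bromo-6-decyl-2-oxo-5,6-dihydro-2H-pyran-3-yl]oxy}decanoate | CCCCCCCCCC[C@H]1CC(Br)=C(O[C@@H](CCCCCCC)CC(=O)OC(C)(C)C)C(=O)O1
F3 | step 9 | (S)-3-{[(S)-4-bromo-6-decyl-2-oxo-5,6-dihydro-2H-pyran-3-yl]oxy}decanoic acid | CCCCCCCCCC[C@H]1CC(Br)=C(O[C@@H](CCCCCCC)CC(=O)O)C(=O)O1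
F4 | step 9 | (S)-4-bromo-6-decyl-3-{[(S)-1-hydroxydecan-3-yl]oxy}-5,6-dihydro-2H-pyran-2-one | CCCCCCCCCC[C@H]1CC(Br)=C(O[C@@H](CCCCCCC)CCO)C(=O)O1
F5 | step 9 | (S)-3-{[(S)-4-bromo-6-decyl-2-oxo-5,6-dihydro-2H-pyran-3-yl]oxy}decanal | CCCCCCCCCC[C@H]1CC(Br)=C(O[C@@H](CCCCCCC)CC=O)C(=O)O1
F6 | step 9 | (2S,6S)-6-decyl-2-heptyl-4-hydroxy-3,4,5,6-tetrahydro-2H-pyrano[2,3-c]pyran-8-one (both C4 epimers) | CCCCCCCCCC[C@H]1CC2=C(O[C@@H](CCCCCCC)CC2O)C(=O)O1
F7 | step 7 | (R)-decane-1,3-diol | CCCCCCC[C@@H](O)CCO
F8 | step 7 | (R)-1-[(tert-butyldimethylsilyl)oxy]decan-3-ol | CCCCCCC[C@@H](O)CCO[Si](C)(C)C(C)(C)C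
F9 | step 7 | (S)-6-decyl-3-{[(S)-1-[(tert-butyldimethylsilyl)oxy]decan-3-yl]oxy}-5,6-dihydro-2H-pyran-2-one | CCCCCCCCCC[C@H]1CC=C(O[C@@H](CCCCCCC)CCO[Si](C)(C)C(C)(C)C)C(=O)O1
F10 | step 7 | (S)-6-decyl-3-{[(S)-1-hydroxydecan-3-yl]oxy}-5,6-dihydro-2H-pyran-2-one | CCCCCCCCCC[C@H]1CC=C(O[C@@H](CCCCCCC)CCO)C(=O)O1
F11 | step 7 | (S)-3-{[(S)-6-decyl-2-oxo-5,6-dihydro-2H-pyran-3-yl]oxy}decanal | CCCCCCCCCC[C@H]1CC=C(O[C@@H](CCCCCCC)CC=O)C(=O)O1
F12 | step 4 | (S,E)-6-decyl-3-[(dimethylamino)methylidene]tetrahydro-2H-pyran-2-one | CCCCCCCCCC[C@H]1CC/C(=C\N(C)C)C(=O)O1
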